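Locants (target numbering, used for all intermediates): ten-ring C1, C2 = CH2; C3 = C=O; C4 = C(CH3)OH; C5 and C8 = CH–O-isobutyryl; C6 = lactone O–CH; C7 = lactone CH; C9 = CHOH; C10 = CHCH3; lactone C11 (α-C), C12 (C=O), C13 (=CH2).
Enabling feature: the C3 carbonyl lies 1,6 to C8 round the ten-membered ring and the C8/C9 oxygens mark a former C8=C9 olefin. That is a cyclodec-5-enone, the oxy-Cope product of a C3–C8 cyclohexanol with vinyl on C3 and propenyl on C8.
Cuts (retro): C8–O/C9–O back to the Z olefin; C1–C10 cut and C3–C8 rejoined (ten-ring to cyclohexane); then C3–C2 (vinyl), C8–C9 (propenyl), C4–O/C5–O (cis-diol), and lactone C12–O6 from an isopropenyl group.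
Forward order of rings: the carvone cyclohexane (C3–C8), then the trans-fused lactone, then the ten-membered ring by four-carbon ring expansion; epoxide, acetonide and ketal rings are temporary.
Stereochemistry: C7 from (R)-carvone; C6 anti to it (Rubottom); C4/C5 by osmylation anti to C6–O; C3 carbinol by addition anti to the axial C4–O; C10 from the E-propenyl group in the chair transition state; C8/C9 by peripheral epoxidation and backside attack of the C3 carbonyl oxygen.

Key step: step 13

Remark: the 9-hydroxy-3-ketone of the target can close to a transannular 3,9-hemiketal; the two are assumed to interconvert freely and the open form is drawn throughout.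

Step 1
Reactants: 1 (R)-(−)-carvone
Product: 3 (5S,6S)-6-(tert-butyldimethylsilyloxy)carvone, via silyl dienol ether 2 (not isolated)
Conditions: LDA, THF, −78 °C; TBSCl, DMPU, −78 → 0 °C; crude 2, mCPBA, NaHCO3, CH2Cl2, −20 °C
Reagents that add atoms: tert-butyldimethylsilyl chloride CC(C)(C)[Si](C)(C)Cl; mCPBA OOC(=O)c1cccc(Cl)c1
Why: Rubottom oxidation of the kinetic cross-conjugated dienol ether, in which the peracid should attack the enol-ether face anti to the neighbouring isopropenyl group and a 1,4-silyl shift should give the silyloxy ketone with C6–O trans to the C7 substituent.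

Step 2
Reactants: 3 (5S,6S)-6-(tert-butyldimethylsilyloxy)carvone
Product: 4 epoxy ketone
Conditions: 30% H2O2, NaOH (cat.), MeOH, 0 °C
Reagents that add atoms: hydrogen peroxide OO
Why: Weitz–Scheffer nucleophilic epoxidation of the enone (hydroperoxide expected anti to the isopropenyl group); both epoxide centres are erased in steps 3 and 4, so their configuration is immaterial.

Step 3
Reactants: 4 epoxy ketone
Product: 5 transposed allylic alcohol
Conditions: N2H4·H2O, AcOH (cat.), MeOH, 0 → 20 °C
Reagents that add atoms: none
Why: Wharton transposition, in which the epoxy-ketone hydrazone should lose N2 to place the oxygen on C3 and the olefin at C4=C5 without touching C6 or C7.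

Step 4
Reactants: 5 transposed allylic alcohol
Product: 6 (4R,5S)-4-silyloxy enone
Conditions: Dess–Martin periodinane, NaHCO3, CH2Cl2, 20 °C
Reagents that add atoms: none
Why: Dess–Martin oxidation of the secondary allylic alcohol should give the enone with the ketone at C3 and the silyloxy group now in the γ-position (C6).

Step 5
Reactants: 6 (4R,5S)-4-silyloxy enone
Product: 7 C12 allylic alcohol
Conditions: SeO2 (0.5 equiv), t-BuOOH, CH2Cl2, 20 °C
Reagents that add atoms: tert-butyl hydroperoxide CC(C)(C)OO (terminal oxidant); selenium dioxide O=[Se]=O (catalytic oxygen carrier)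
Why: Sharpless SeO2/t-BuOOH allylic oxidation (ene reaction then [2,3] shift) should act only on the electron-rich 1,1-disubstituted isopropenyl group, at its methyl, since the enone olefin is deactivated.

Step 6
Reactants: 7 C12 allylic alcohol
Product: 8 enone diol
Conditions: HF·pyridine, THF, 0 → 20 °C
Reagents that add atoms: none
Why: fluoride-induced silyl ether cleavage should free the C6 hydroxyl under non-basic conditions that leave the γ-oxy enone intact.

Step 7
Reactants: 8 enone diol
Product: 11 trans-fused alpha-methylene lactone enone, via hydroxy enal 9 (not isolated), via lactol 10 (not isolated)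
Conditions: TEMPO (10 mol %), PhI(OAc)2 (2.5 equiv), CH2Cl2, 20 °C
Reagents that add atoms: none
Why: TEMPO/PhI(OAc)2 oxidative lactonisation, in which the primary allylic alcohol should be oxidised selectively to the enal, close onto the C6 hydroxyl as the lactol and be oxidised on to the trans-fused α-methylene-γ-butyrolactone.

Step 8
Reactants: 11 trans-fused alpha-methylene lactone enone
Product: 12 dimethylamine adduct
Conditions: Me2NH (2 M in THF), EtOH, 0 → 20 °C
Reagents that add atoms: dimethylamine CNC
Why: aza-Michael addition to the exo-methylene lactone (far more electrophilic than the trisubstituted enone) masks the acrylate; protonation on the open face should place CH2NMe2 anti to C8, at a centre (C11) that is erased again in step 14.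

Step 9
Reactants: 12 dimethylamine adduct
Product: 13 C4,C5-cis-diol
Conditions: OsO4 (5 mol %), NMO (2 equiv), acetone/H2O 4:1, 20 °C
Reagents that add atoms: osmium tetroxide O=[Os](=O)(=O)=O (catalytic oxygen carrier); N-methylmorpholine N-oxide C[N+]1([O-])CCOCC1 (terminal oxidant)
Why: Upjohn dihydroxylation of the enone, with osmylation expected anti to the allylic C6–O bond (Kishi's empirical rule), so that the C4 and C5 hydroxyls are cis to each other and trans to C6–O.

Step 10
Reactants: 13 C4,C5-cis-diol
Product: 14 acetonide ketone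
Conditions: Me2C(OMe)2, TsOH·H2O (1.2 equiv, the first equivalent protonates the amine), acetone, 20 °C; NaHCO3
Reagents that add atoms: 2,2-dimethoxypropane COC(C)(C)OC
Why: acid-catalysed acetonide formation on the cis tertiary/secondary diol, which locks the ring (C4–O axial, C5–O equatorial) for the later facial control.

Step 11
Reactants: 14 acetonide ketone; 15 (E)-1-bromoprop-1-ene
Product: 17 C8-(E)-propenyl ketone, via lithium enolate 16 (not isolated)
Conditions: LiHMDS (2.2 equiv), THF, −78 → 0 °C; 15, Pd2(dba)3 (2.5 mol %), Q-Phos (6 mol %), 20 → 45 °C; AcOH, −78 °C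
Reagents that add atoms: (E)-1-bromoprop-1-ene C/C=C/Br
Why: Pd-catalysed α-alkenylation of a ketone enolate at C8, the only enolisable position; oxidative addition and reductive elimination should retain the E geometry, and kinetic axial α-protonation of the product dienolate should leave the propenyl group equatorial, trans to the C7 substituent.

Step 12
Reactants: 17 C8-(E)-propenyl ketone; 18 vinylmagnesium bromide
Product: 19 C3 vinyl carbinol
Conditions: CeCl3 (2.5 equiv, dried), 18 (2.2 equiv), THF, −78 °C; aq NH4Cl
Reagents that add atoms: vinylmagnesium bromide C=C[Mg]Br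
Why: Imamoto organocerium 1,2-addition (non-basic, ketone-selective over the lactone); the nucleophile should enter axially on the face anti to the axial C4–O bond of the acetonide (Felkin–Anh and steric control), putting the vinyl group cis to the C8 propenyl group.

Step 13
Reactants: 19 C3 vinyl carbinol
Product: 22 (Z)-cyclodecenone, via potassium alkoxide 20 (not isolated), via potassium enolate 21 (not isolated)
Conditions: KHMDS (1.1 equiv), 18-crown-6 (1.2 equiv), THF, −78 → 25 °C; aq NH4Cl, −78 °C
Reagents that add atoms: none
Why: Deprotonation gives alkoxide 20, whose C3–C8 σ bond is flanked by the vinyl and propenyl π bonds, so a charge-accelerated [3,3]-sigmatropic shift (anionic oxy-Cope rearrangement) should break C3–C8 while forming C1–C10 and give enolate 21, protonated to 22 on quench. The closest known reaction type is the potassium alkoxide/18-crown-6 rearrangement of 1,2-dialkenylcyclohexanols to cyclodec-5-enones used for germacranes. The ten-membered ring is therefore closed by a four-carbon ring expansion of the cyclohexane (bond exchange inside a bicyclic chair-like six-centre transition state) and not by end-to-end cyclisation, so no high dilution is needed. C10 is the only new stereocentre: with the cyclohexane locked by the trans-lactone and the acetonide, the cis-dialkenyl isomer (vinyl axial, propenyl equatorial) has a single chair transition state, in which the E-propenyl methyl is pseudo-equatorial and C1 bonds to the C10 face that gives the required (R) centre, while C7 is pseudo-axial so that the C8=C9 olefin emerges Z. The step needs chair over boat selectivity and rearrangement faster than lactone enolisation or β-loss of dimethylamine; the first is secured by the locked ring geometry, the second by fast O–H deprotonation and the large rate acceleration of the crown-ether-separated potassium alkoxide at or below room temperature.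

Step 14
Reactants: 22 (Z)-cyclodecenone
Product: 25 keto epoxide, via amine N-oxide 23 (not isolated), via methylene lactone olefin 24 (not isolated)
Conditions: dimethyldioxirane (2.3 equiv, acetone), CH2Cl2, −20 → 20 °C
Reagents that add atoms: dimethyldioxirane CC1(C)OO1
Why: N-oxidation then Cope elimination should unmask the α-methylene lactone, and neutral dioxirane epoxidation should then occur only on the Z olefin (the acrylate is electron-poor), on its peripheral face turned away from the transannular C3 carbonyl, which fixes C8–O as required and places C9–O for later inversion.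

Step 15
Reactants: 25 keto epoxide; 26 isobutyric anhydride
Product: 29 bridged methyl ketal diol, via bridged acyl ketal 27 (not isolated), via methyl ketal acetonide 28 (not isolated)
Conditions: 26 (3 equiv), TMSOTf (10 mol %), CH2Cl2, −40 → −10 °C; then MeOH, CSA (20 mol %), 0 → 20 °C
Reagents that add atoms: isobutyric anhydride CC(C)C(=O)OC(=O)C(C)C; methanol CO
Why: Proposed new method: the acyl triflate formed in situ should O-acylate the epoxide, and the transannular C3 carbonyl oxygen should then open it at C9 from the inner face (6-exo, inversion), so that the epoxide oxygen stays on C8 as its isobutyrate and the C3 oxocarbenium ion is captured from outside by isobutyrate (27) and exchanged for methoxide (28); if plain Lewis-acid activation comes first, the same product should arise through the internal 6,8-dioxabicyclo[3.2.1]octane ketal and its acylative cleavage at O8, which keeps the six-membered oxocarbenium ion; closest known reaction types are Lewis-acid-catalysed opening of epoxides by anhydrides, acid-induced cyclisation of keto epoxides to bicyclic ketals and acetolysis of 1,6-anhydro sugars; the acidic methanol also removes the acetonide, leaving C9–O locked in the ketal.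

Step 16
Reactants: 29 bridged methyl ketal diol; 26 isobutyric anhydride
Product: 30 bis(isobutyrate) methyl ketal
Conditions: 26 (1.5 equiv), Et3N, DMAP (10 mol %), CH2Cl2, 0 → 20 °C
Reagents that add atoms: isobutyric anhydride CC(C)C(=O)OC(=O)C(C)C
Why: DMAP-catalysed acylation of the C5 hydroxyl, the only secondary alcohol present, since the C4 hydroxyl is tertiary and C9–O is held in the ketal.

Step 17
Reactants: 30 bis(isobutyrate) methyl ketal
Product: 31 target CNP0396108.1
Conditions: 1 M HCl, THF/H2O, 0 → 20 °C
Reagents that add atoms: water O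
Why: acid-catalysed hydrolysis of the mixed methyl ketal should release the C3 ketone and the C9 hydroxyl under conditions that spare the two secondary isobutyrates and the α-methylene lactone.

Compound list
1 | (R)-(−)-carvone, (5R)-2-methyl-5-(prop-1-en-2-yl)cyclohex-2-en-1-one | C=C(C)[C@@H]1CC=C(C)C(=O)C1 | starting material
2 | tert-butyldimethylsilyl dienol ether of 1 (cross-conjugated, enol ether towards C6) | C=C(C)[C@@H]1CC=C(C)C(O[Si](C)(C)C(C)(C)C)=C1 | intermediate
3 | (5S,6S)-6-(tert-butyldimethylsilyloxy)-2-methyl-5-(prop-1-en-2-yl)cyclohex-2-en-1-one (OTBS trans to isopropenyl) | C=C(C)[C@@H]1CC=C(C)C(=O)[C@H]1O[Si](C)(C)C(C)(C)C | intermediate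
4 | 2,3-epoxide of 3 (epoxide anti to isopropenyl, syn to OTBS) | C=C(C)[C@@H]1C[C@H]2O[C@@]2(C)C(=O)[C@H]1O[Si](C)(C)C(C)(C)C | intermediate
5 | 4-(tert-butyldimethylsilyloxy)-2-methyl-5-(prop-1-en-2-yl)cyclohex-2-en-1-ol (OH and OTBS cis, both trans to isopropenyl) | C=C(C)[C@@H]1C[C@@H](O)C(C)=C[C@H]1O[Si](C)(C)C(C)(C)C | intermediate
6 | (4R,5S)-4-(tert-butyldimethylsilyloxy)-2-methyl-5-(prop-1-en-2-yl)cyclohex-2-en-1-one | C=C(C)[C@@H]1CC(=O)C(C)=C[C@H]1O[Si](C)(C)C(C)(C)C | intermediate
7 | (4R,5S)-4-(tert-butyldimethylsilyloxy)-5-(3-hydroxyprop-1-en-2-yl)-2-methylcyclohex-2-en-1-one | C=C(CO)[C@@H]1CC(=O)C(C)=C[C@H]1O[Si](C)(C)C(C)(C)C | intermediate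
8 | (4R,5S)-4-hydroxy-5-(3-hydroxyprop-1-en-2-yl)-2-methylcyclohex-2-en-1-one | C=C(CO)[C@@H]1CC(=O)C(C)=C[C@H]1O | intermediate
9 | hydroxy enal (primary alcohol of 8 oxidised to the aldehyde) | C=C(C=O)[C@@H]1CC(=O)C(C)=C[C@H]1O | intermediate
10 | lactol of 9 with the C6 hydroxyl (both anomers) | C=C1C(O)O[C@@H]2C=C(C)C(=O)C[C@@H]12 | intermediate
11 | trans-fused α-methylene-γ-butyrolactone enone (6-methyl-3-methylidene-3a,4-dihydro-1-benzofuran-2,5(3H,7aH)-dione, C6–O and C7–C11 anti) | C=C1C(=O)O[C@@H]2C=C(C)C(=O)C[C@@H]12 | intermediate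
12 | 13-dimethylamino-11,13-dihydro derivative of 11 (CH2NMe2 anti to C8) | CN(C)C[C@@H]1C(=O)O[C@@H]2C=C(C)C(=O)C[C@@H]12 | intermediate
13 | C4,C5-cis-diol of 12 (both hydroxyls anti to C6–O) | CN(C)C[C@@H]1C(=O)O[C@@H]2[C@@H](O)[C@@](C)(O)C(=O)C[C@@H]12 | intermediate
14 | 4,5-O-isopropylidene derivative of 13 | CN(C)C[C@@H]1C(=O)O[C@@H]2[C@H]3OC(C)(C)O[C@@]3(C)C(=O)C[C@@H]12 | intermediate
15 | (E)-1-bromoprop-1-ene | C/C=C/Br | starting material
16 | lithium enolate of 14 (C3–O, C3=C8) | CN(C)C[C@@H]1C(=O)O[C@@H]2[C@H]3OC(C)(C)O[C@@]3(C)C([O-])=C[C@@H]12.[Li+] | intermediate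
17 | 14 carrying an (E)-prop-1-enyl group on C8, trans to C7–C11 | CN(C)C[C@@H]1C(=O)O[C@@H]2[C@H]3OC(C)(C)O[C@@]3(C)C(=O)[C@H](/C=C/C)[C@@H]12 | intermediate
18 | vinylmagnesium bromide | C=C[Mg]Br | starting material
19 | C3 tertiary alcohol of 17 (vinyl cis to the C8 propenyl and anti to C4–O; OH cis to C4–O) | CN(C)C[C@@H]1C(=O)O[C@@H]2[C@H]3OC(C)(C)O[C@@]3(C)[C@](O)(C=C)[C@H](/C=C/C)[C@@H]12 | intermediate
20 | potassium alkoxide of 19 | CN(C)C[C@@H]1C(=O)O[C@@H]2[C@H]3OC(C)(C)O[C@@]3(C)[C@]([O-])(C=C)[C@H](/C=C/C)[C@@H]12.[K+] | intermediate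
21 | potassium C2=C3 enolate of 22 | CN(C)C[C@@H]1C(=O)O[C@H]2[C@H]1/C=C\[C@H](C)C/C=C(\[O-])[C@]3(C)OC(C)(C)O[C@H]23.[K+] | intermediate
22 | ten-membered ketone: (8Z,10R)-cyclodec-8-en-3-one with 4,5-O-isopropylidene, trans-6,12-lactone and 13-dimethylamino group | CN(C)C[C@@H]1C(=O)O[C@H]2[C@H]1/C=C\[C@H](C)CCC(=O)[C@]3(C)OC(C)(C)O[C@H]23 | intermediate
23 | N-oxide of 22 | C[N+](C)([O-])C[C@@H]1C(=O)O[C@H]2[C@H]1/C=C\[C@H](C)CCC(=O)[C@]3(C)OC(C)(C)O[C@H]23 | intermediate
24 | α-methylene lactone with free C8=C9 (Z) olefin | C=C1C(=O)O[C@H]2[C@H]1/C=C\[C@H](C)CCC(=O)[C@]3(C)OC(C)(C)O[C@H]23 | intermediate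
25 | 8,9-cis-epoxide of 24 (oxygen on the peripheral face) | C=C1C(=O)O[C@H]2[C@H]1[C@H]4O[C@H]4[C@H](C)CCC(=O)[C@]3(C)OC(C)(C)O[C@H]23 | intermediate
26 | isobutyric anhydride | CC(C)C(=O)OC(=O)C(C)C | starting material
27 | bridged acyl ketal: 3,9-epoxy bridge, 3-O-isobutyryl, 8-O-isobutyryl, 4,5-acetonide | C=C1C(=O)O[C@H]2[C@H]1[C@@H](OC(=O)C(C)C)[C@H]3[C@H](C)CC[C@](OC(=O)C(C)C)(O3)[C@]4(C)OC(C)(C)O[C@H]24 | intermediate
28 | bridged methyl ketal: 3,9-epoxy bridge, 3-OMe, 8-O-isobutyryl, 4,5-acetonide | C=C1C(=O)O[C@H]2[C@H]1[C@@H](OC(=O)C(C)C)[C@H]3[C@H](C)CC[C@](OC)(O3)[C@]4(C)OC(C)(C)O[C@H]24 | intermediate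
29 | bridged methyl ketal with free C4 and C5 hydroxyls and 8-O-isobutyryl | C=C1C(=O)O[C@H]2[C@H]1[C@@H](OC(=O)C(C)C)[C@H]3[C@H](C)CC[C@](OC)(O3)[C@](C)(O)[C@@H]2O | intermediate
30 | bridged methyl ketal 5,8-bis(isobutyrate) | C=C1C(=O)O[C@H]2[C@H]1[C@@H](OC(=O)C(C)C)[C@H]3[C@H](C)CC[C@](OC)(O3)[C@](C)(O)[C@@H]2OC(=O)C(C)C | intermediate
31 | CNP0396108.1 (4R,5R,6S,7R,8R,9R,10R) | C=C1C(=O)O[C@H]2[C@H]1[C@@H](OC(=O)C(C)C)[C@H](O)[C@H](C)CCC(=O)[C@](C)(O)[C@@H]2OC(=O)C(C)C | target

Total step count: 17. Longest linear sequence: 17 steps (from 1).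

Steps most likely to fail

Step 15. The activated epoxide may be captured from outside by isobutyrate or triflate instead of by the C3 carbonyl, the acetonide may be lost acylatively, or the ketal may be cleaved at the wrong oxygen. The fallback sets out from 25 and uses two separate, known operations. Catalytic CSA in CH2Cl2 at 0 °C should drive the acid-induced keto-epoxide cyclisation to the internal ketal F1, in which C3 is bonded to both O8 and O9. F1 is isolated and cleaved under acetolysis-type conditions (isobutyric anhydride, cat. TfOH, 0 °C), which, as for 1,6-anhydro sugars, should break the C3–O8 bond and give 27. Methanolysis as in step 15 then returns to the route at 29.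

Step 13. Under the strongly basic conditions the lactone may be enolised and lose dimethylamine, or a slow rearrangement of the cis isomer may give way to fragmentation. The fallback sets out from 19 and uses the neutral thermal variant. Silylation with N-(trimethylsilyl)imidazole gives the trimethylsilyl ether F2. Heating in degassed o-dichlorobenzene at 180–200 °C (siloxy-Cope rearrangement through the same chair) should give the silyl enol ether F3. Aqueous citric acid in THF hydrolyses it, returning to the route at 22.

Step 11. The excess base may move the new β,γ-double bond into conjugation with the ketone, or lactone deprotonation may compete. The fallback sets out from 14: LDA then allyl bromide gives the 8-allyl ketone F4 (allyl trans to the C7 substituent). A one-position olefin migration with H2-activated [Ir(cod)(PMePh2)2]PF6 in THF should then give the (E)-propenyl ketone, returning to the route at 17.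

Further compounds
F1 | step 15 | internal ketal of 25 (C3 bonded to O8 and O9, 6,8-dioxabicyclo[3.2.1]octane unit, acetonide retained) | C=C1C(=O)O[C@H]2[C@H]1[C@@H]5[C@H]3[C@H](C)CC[C@@](O5)(O3)[C@]4(C)OC(C)(C)O[C@H]24
F2 | step 13 | trimethylsilyl ether of 19 | CN(C)C[C@@H]1C(=O)O[C@@H]2[C@H]3OC(C)(C)O[C@@]3(C)[C@](O[Si](C)(C)C)(C=C)[C@H](/C=C/C)[C@@H]12
F3 | step 13 | trimethylsilyl C2=C3 enol ether of 22 | CN(C)C[C@@H]1C(=O)O[C@H]2[C@H]1/C=C\[C@H](C)C/C=C(\O[Si](C)(C)C)[C@]3(C)OC(C)(C)O[C@H]23
F4 | step 11 | 8-allyl ketone (allyl trans to C7–C11) | CN(C)C[C@@H]1C(=O)O[C@@H]2[C@H]3OC(C)(C)O[C@@]3(C)C(=O)[C@H](CC=C)[C@@H]12
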